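An easy subtraction comes first: each Xp made has taken one Xb, so [Xb] is the Xb charged minus [Xp].

the same everywhere: Xc 0.00200 M
- Monday's: Xa 0.100 M; Xb 0.0800 M
- Wednesday's: Xa 0.0600 M; Xb 0.0400 M
- Sunday's: Xa 0.0500 M; Xb 0.0800 M
- Saturday's: Xa 0.100 M; Xb 0.0800 M; time 420 h

| run | time / h | [Xp] / M |
|---|---|---|
| Monday's run | 6.8 | 0.0262 |
| Monday's run | 11 | 0.0355 |
| Monday's run | 17 | 0.0439 |
| Monday's run | 27 | 0.0516 |
| Monday's run | 43 | 0.0591 |
| Monday's run | 68 | 0.0642 |
| Monday's run | 110 | 0.0695 |
| Monday's run | 170 | 0.0705 |
| Wednesday's run | 6.8 | 0.0107 |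
| Wednesday's run | 11 | 0.0146 |
| Wednesday's run | 17 | 0.0179 |
| Wednesday's run | 27 | 0.0229 |
| Wednesday's run | 43 | 0.0269 |
| Wednesday's run | 68 | 0.0309 |
| Wednesday's run | 110 | 0.0331 |
| Wednesday's run | 170 | 0.0345 |
| Sunday's run | 6.8 | 0.0172 |
| Sunday's run | 11 | 0.0224 |
| Sunday's run | 17 | 0.0280 |
| Sunday's run | 27 | 0.0341 |
| Sunday's run | 43 | 0.0405 |
| Sunday's run | 68 | 0.0444 |
| Sunday's run | 110 | 0.0475 |
| Sunday's run | 170 | 0.0495 |

(readings scatter by 5 × 10⁻⁴ M)

- Overall: Xa + Xb -> Xp, with Xc as catalyst.
- Constant volume, constant temperature.
- What is held in complexes is read along with the free species.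
- An order is taken over about fifteen percent of the charge, up and down.

- the power of [Xb] that the first rate follows, about the charge of the Monday's run; measure it at two percent of Xa made into Xp
- the power of [Xa] that the first rate follows, about the charge of the Monday's run; measure it at two percent of Xa made into Xp (one fixed amount of Xp, the same in the runs compared)
- the Wednesday's run starts with 0.0400 M less of Xa and of Xb than the Monday's run, and with no Xp. Compared where both hold the same amount of Xa, once fifteen percent of what the Wednesday's run was charged with has turned into Xp, is the Wednesday's run faster, slower or alike (within a tenth)?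
- Xp in the Saturday's run at 420 h, as a share of the Xa charged

The Saturday's flask repeats the Monday's charge. Xb is its limiting reagent, 0.0800 M against 0.100 M of Xa, so the cap on Xp is 80.0 % of the Xa charged. I work with the fraction of Xb left. At 170 h in the Monday's run the depth is 2.13, the logarithm of Xb charged over Xb left. One reading's scatter moves it by 0.0526.

Now I turn the question round: what must be true for the Saturday's flask to reach its cap? At the cap the fraction left is zero, so the depth must keep climbing. In the Monday's run it starts at this pace:

early pace = 0.0583 /h

Suppose the catalyst stays intact and the rate is first order in [Xb] and in [Xa]. Then the late pace falls with the Xa left: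

pace needed = early pace × [Xa] / Xa charged = 0.0172 /h

pace read, Monday's last two readings = 0.00167 /h

This rough reading is lower by a factor of 10.3, so I don't expect the cap. The pace has fallen, so over the remaining 250 h I let the depth climb at half the late pace:

depth at 420 h = 2.34, so Xp = 72.3 % of the Xa charged

The forecast gives 0.95 for the order in Xb, 0.55 for the order in Xa, faster for the Wednesday's run and 73.5 % for the Saturday's run: “Monday has nearly stalled by 170 h at 0.0705, creeping perhaps to 0.073–0.075.” Its share stands above mine.

The flask gives 1.0, 0.74, faster and 72.5 %. The order in Xa stands above the forecast's.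

    Xc + Xa ⇌ Xc.Xa, settled at all times (3.830 /M)
    Xc.Xa + Xb → Xp + Xc + Xh (131.0 /M/h)
    Xc.Xa → L + Xa (0.1098 /h)

With the reaction of Xc.Xa to L + Xa taken away, the Saturday's run comes to 80.0 % at 420 h instead of 72.5 %, so that reaction holds it down. Each Xc.Xa either meets Xb or is lost, so the Xc charged buys a fixed depth:

depth = 131 /M/h × 0.00200 M / 0.110 /h = 2.38

The Saturday's share reads as a depth of 2.37, up from the 2.13 of the Monday's run at 170 h. The Wednesday's run holds the same Xc, so that depth allows it 0.0363 M of Xp, and its last reading is 0.0345 M.

The runs were generated by integration for an exercise; noise was put on by code.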